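**Plan**

1. Retrosynthesis: cut the C6–O acyl bond (angelate); trace C6–OH to the C6 ketone and the ketone to an exocyclic C6=CH2; then undo ring B by removing the C8–OH bond and re-forming C6–C8. This gives a five-membered ring (C5, C6, C8, C9, C10) carrying a cyclopropane whose CH2 is C7. Cut that CH2 (CH2I2), then C6=C8 (aldol), and reconnect C7–C8 to reach ring B of sclareol.
2. Forward: ring A and the side chain of (−)-sclareol are kept. Ring B is opened at C7=C8, reclosed one carbon smaller by aldol condensation (the old C7 becomes an exocyclic carbon on C6), cyclopropanated, and enlarged back to six members in the key step.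
3. Enabling feature: in ring B the tertiary carbinol C8 lies 1,3 to C6 across the methylene C7. With C6 as an sp2 carbon, C8–OH is homoallylic, which is the retron of a cyclopropylcarbinyl-to-homoallyl ring enlargement of a bicyclo[3.1.0]hexane.
4. Stereochemistry: C5, C9, C10 and C13 come unchanged from sclareol. C8 is rebuilt by α-face cyclopropanation and anti capture of water. C6 is set by an equilibrating dissolving-metal reduction (equatorial OH). The Z alkene comes from angelic acid.
5. Carbon count: the original C7 leaves as formaldehyde in step 8; C7 of the target is the CH2 of CH2I2.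

Key step: step 7

Remark (assumption): the target is read as (13R)-6α-angeloyloxylabd-14-ene-8α,13-diol; labdane numbering is used throughout, and commercial (−)-sclareol is taken to be the 5S,8R,9R,10S,13R compound of SMILES 1.

**Step 1**
Reactants: 1 (−)-sclareol
Product: 2 13-O-triethylsilylsclareol
Conditions: TESOTf (1.05 equiv), 2,6-lutidine, CH2Cl2, −78 °C
Reagents that add atoms: triethylsilyl trifluoromethanesulfonate, CC[Si](CC)(CC)OS(=O)(=O)C(F)(F)F
Why: Silyl ether formation; the side-chain tertiary allylic 13-OH is far more accessible than the ring 8-OH (flanked by C9 and the axial C17 methyl), so one equivalent at low temperature should silylate O-13 only.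

**Step 2**
Reactants: 2 13-O-triethylsilylsclareol
Product: 3 (13R)-13-(triethylsilyloxy)labda-7,14-diene
Conditions: Burgess reagent (MeO2C–N−–SO2–N+Et3), benzene, 50 °C; chromatography on AgNO3-impregnated silica
Reagents that add atoms: none
Why: Burgess dehydration (syn elimination of the 8-sulfamate) should take the cis axial 7α-hydrogen and give mainly the trisubstituted 7-ene, the neutral conditions sparing the allylic silyl ether.

**Step 3**
Reactants: 3 (13R)-13-(triethylsilyloxy)labda-7,14-diene
Product: 5 keto aldehyde (13R)-8-oxo-13-(triethylsilyloxy)-7,8-secolabd-14-en-7-al, via ring-B epoxide 4 (not isolated)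
Conditions: mCPBA, NaHCO3, CH2Cl2, 0 °C; then H5IO6, THF–H2O, 0 °C
Reagents that add atoms: mCPBA, O=C(OO)c1cccc(Cl)c1; water, O
Why: Prilezhaev epoxidation is selective for the electron-rich trisubstituted ring alkene over the vinyl group (α face), and periodic acid then hydrates the epoxide and cleaves the glycol (Malaprade cleavage) to the C7 aldehyde and the C8 methyl ketone, the epoxide stereocentres being destroyed.

**Step 4**
Reactants: 5 keto aldehyde
Product: 6 B-nor enal (cyclopentene C5–C6=C8–C9–C10 with CHO, the old C7, on C6 and CH3 on C8)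
Conditions: Bn2NH·CF3CO2H (dibenzylammonium trifluoroacetate), benzene, 50 °C
Reagents that add atoms: none
Why: Amine-salt-mediated intramolecular aldol condensation: the enamine of the aldehyde (C6 nucleophile) adds to the C8 ketone in a 5-exo-trig closure and water is lost to the tetrasubstituted enal, the weakly acidic medium leaving C9 (α to the ketone) unepimerised.

**Step 5**
Reactants: 6 B-nor enal
Product: 7 B-nor allylic alcohol (CH2OH on C6)
Conditions: NaBH4, CeCl3·7H2O, MeOH, 0 °C
Reagents that add atoms: none
Why: Luche reduction gives clean 1,2-reduction of the hindered enal to the primary allylic alcohol and creates no stereocentre.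

**Step 6**
Reactants: 7 B-nor allylic alcohol
Product: 8 cyclopropyl carbinol (CH2 bridge on the α face between C6 and C8; CH2OH on C6, CH3 on C8)
Conditions: Et2Zn, CH2I2, CH2Cl2, 0 °C to rt
Reagents that add atoms: diiodomethane, ICI
Why: Hydroxyl-assisted Simmons–Smith cyclopropanation (Furukawa variant) of the tetrasubstituted allylic alcohol delivers CH2 to the α face, anti to the C10 methyl and the C9 side chain, which fixes the configurations at C6 and C8; the vinyl group, lacking a free OH, stays untouched.

**Step 7**
Reactants: 8 cyclopropyl carbinol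
Product: 10 (13R)-6-methylidene-13-(triethylsilyloxy)labd-14-en-8α-ol, via mesylate 9 (not isolated)
Conditions: Ms2O, Et3N, CH2Cl2, −40 °C; then acetone–H2O (3:1), NaHCO3, −40 °C to rt
Reagents that add atoms: water, O
Why: The primary cyclopropylcarbinyl mesylate ionises with participation of the strained C6–C8 bond shared by the cyclopropane and the five-membered ring, so the charge moves to the tertiary C8 while C6 becomes sp2 (exocyclic C6=CH2) and the bridging CH2 becomes C7 of a six-membered ring B. The closest known reaction type is the cyclopropylcarbinyl-to-homoallyl rearrangement (reopening of 3,5-cyclosteroids; solvolysis of chrysanthemyl esters to tertiary homoallylic alcohols). No ring is closed by bond formation: the five-membered ring is enlarged by one carbon through fission of its fusion bond, so no exo or endo mode applies. The new stereocentre C8 is set by capture of water anti to the departing C6 (inversion) from the α-face cyclopropane, which puts OH equatorial (8α) and CH3 axial (8β); equatorial approach away from the axial C10 methyl points the same way if the cation is fully open. The step needs cleavage of the internal C6–C8 bond and not the external C6–C7 bond, which is secured because only the former gives a tertiary cation and releases all ring strain, while a cyclobutyl shift would put the charge at a bridgehead of a bicyclo[2.1.1]hexane. The NaHCO3 buffer should favour capture by water over proton loss and keep the silyl ether intact.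

**Step 8**
Reactants: 10 6-methylidene-8α-ol
Product: 12 (13R)-8α-hydroxy-13-(triethylsilyloxy)labd-14-en-6-one, via spiro-epoxide 11 (not isolated)
Conditions: mCPBA, NaHCO3, CH2Cl2, 0 °C; then H5IO6, THF–H2O, 0 °C
Reagents that add atoms: mCPBA, O=C(OO)c1cccc(Cl)c1; water, O
Why: The 1,1-disubstituted exocyclic alkene is epoxidised in preference to the vinyl group, and periodic acid cleaves the derived glycol (Malaprade cleavage), releasing the old C7 as formaldehyde and leaving the C6 ketone with the stable trans ring fusion at C5.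

**Step 9**
Reactants: 12 6-ketone
Product: 13 (13R)-13-(triethylsilyloxy)labd-14-ene-6α,8α-diol
Conditions: Li (2.5 equiv), NH3(l), THF, t-BuOH, −78 °C; then NH4Cl
Reagents that add atoms: none
Why: Dissolving-metal ketone reduction goes through a ketyl and carbanion that are protonated to the thermodynamically favoured equatorial 6α-alcohol (an axial 6β-OH would be syn-axial to the C17, C19 and C20 methyls), the sense opposite to hydride reagents and the one seen for hindered 11-oxo steroids; low temperature and limited lithium spare the allylic silyl ether and outrun retro-aldol cleavage.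

**Step 10**
Reactants: 13 6α,8α-diol; 14 angelic acid
Product: 16 (13R)-6α-angeloyloxy-13-(triethylsilyloxy)labd-14-en-8α-ol, via mixed anhydride 15 (not isolated)
Conditions: 14, 2,4,6-trichlorobenzoyl chloride, Et3N, toluene, rt; then 13, toluene, 80 °C
Reagents that add atoms: angelic acid, C/C=C(/C)C(=O)O
Why: Yamaguchi-type esterification through the mixed anhydride, run without a nucleophilic catalyst, acylates the secondary equatorial 6-OH (the tertiary 8-OH is inert) and keeps the Z geometry of the angelate.

**Step 11**
Reactants: 16 silyl-protected angelate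
Product: 17 target, (13R)-6α-angeloyloxylabd-14-ene-8α,13-diol
Conditions: HF·pyridine, pyridine, THF, 0 °C to rt
Reagents that add atoms: none
Why: Fluoride-mediated desilylation under buffered conditions frees the tertiary allylic 13-OH without ionising it or isomerising the angelate.

**Compound list**

1 | (−)-sclareol, (13R)-labd-14-ene-8α,13-diol | C=C[C@](C)(O)CC[C@@H]1[C@@]2(C)CCCC(C)(C)[C@@H]2CC[C@@]1(C)O | starting material
2 | (13R)-13-(triethylsilyloxy)labd-14-en-8α-ol | C=C[C@](C)(O[Si](CC)(CC)CC)CC[C@@H]1[C@@]2(C)CCCC(C)(C)[C@@H]2CC[C@@]1(C)O | intermediate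
3 | (13R)-13-(triethylsilyloxy)labda-7,14-diene | C=C[C@](C)(O[Si](CC)(CC)CC)CC[C@@H]1[C@@]2(C)CCCC(C)(C)[C@@H]2CC=C1C | intermediate
4 | (13R)-7α,8α-epoxy-13-(triethylsilyloxy)labd-14-ene | C=C[C@](C)(O[Si](CC)(CC)CC)CC[C@@H]1[C@@]2(C)CCCC(C)(C)[C@@H]2C[C@H]3O[C@@]13C | intermediate (not isolated)
5 | (13R)-8-oxo-13-(triethylsilyloxy)-7,8-secolabd-14-en-7-al (CH2CHO on C5, acetyl on C9) | C=C[C@](C)(O[Si](CC)(CC)CC)CC[C@@H](C(C)=O)[C@@]1(C)CCCC(C)(C)[C@@H]1CC=O | intermediate
6 | B-nor enal: cyclopentene C5–C6=C8–C9–C10 trans-fused to ring A, CHO (old C7) on C6, CH3 on C8, silyloxy side chain on C9 | C=C[C@](C)(O[Si](CC)(CC)CC)CC[C@H]1C(C)=C(C=O)[C@H]2C(C)(C)CCC[C@]12C | intermediate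
7 | B-nor allylic alcohol: as 6 with CH2OH on C6 | C=C[C@](C)(O[Si](CC)(CC)CC)CC[C@H]1C(C)=C(CO)[C@H]2C(C)(C)CCC[C@]12C | intermediate
8 | cyclopropyl carbinol: as 7 with an α-face CH2 bridging C6 and C8 (bicyclo[3.1.0]hexane) | C=C[C@](C)(O[Si](CC)(CC)CC)CC[C@H]1[C@]3(C)C[C@]3(CO)[C@H]2C(C)(C)CCC[C@]12C | intermediate
9 | methanesulfonate of 8 | C=C[C@](C)(O[Si](CC)(CC)CC)CC[C@H]1[C@]3(C)C[C@]3(COS(C)(=O)=O)[C@H]2C(C)(C)CCC[C@]12C | intermediate (not isolated)
10 | (13R)-6-methylidene-13-(triethylsilyloxy)labd-14-en-8α-ol | C=C[C@](C)(O[Si](CC)(CC)CC)CC[C@@H]1[C@@]2(C)CCCC(C)(C)[C@@H]2C(=C)C[C@@]1(C)O | intermediate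
11 | spiro-epoxide of 10 at C6 (oxygen α) | C=C[C@](C)(O[Si](CC)(CC)CC)CC[C@@H]1[C@@]2(C)CCCC(C)(C)[C@@H]2[C@]3(CO3)C[C@@]1(C)O | intermediate (not isolated)
12 | (13R)-8α-hydroxy-13-(triethylsilyloxy)labd-14-en-6-one | C=C[C@](C)(O[Si](CC)(CC)CC)CC[C@@H]1[C@@]2(C)CCCC(C)(C)[C@@H]2C(=O)C[C@@]1(C)O | intermediate
13 | (13R)-13-(triethylsilyloxy)labd-14-ene-6α,8α-diol | C=C[C@](C)(O[Si](CC)(CC)CC)CC[C@@H]1[C@@]2(C)CCCC(C)(C)[C@@H]2[C@@H](O)C[C@@]1(C)O | intermediate
14 | angelic acid, (Z)-2-methylbut-2-enoic acid | C/C=C(/C)C(=O)O | starting material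
15 | angelic 2,4,6-trichlorobenzoic anhydride | C/C=C(/C)C(=O)OC(=O)c1c(Cl)cc(Cl)cc1Cl | intermediate (not isolated)
16 | (13R)-6α-angeloyloxy-13-(triethylsilyloxy)labd-14-en-8α-ol | C=C[C@](C)(O[Si](CC)(CC)CC)CC[C@@H]1[C@@]2(C)CCCC(C)(C)[C@@H]2[C@@H](OC(=O)/C(C)=C\C)C[C@@]1(C)O | intermediate
17 | (13R)-6α-angeloyloxylabd-14-ene-8α,13-diol | C=C[C@](C)(O)CC[C@@H]1[C@@]2(C)CCCC(C)(C)[C@@H]2[C@@H](OC(=O)/C(C)=C\C)C[C@@]1(C)O | target

**Totals**

Total step count: 11. Longest linear sequence: 11 steps (1 to 17); angelic acid 14 enters in step 10.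

**Steps most likely to fail**

Step 2: poor regioselectivity in the loss of water. The 8-sulfamate can also take a hydrogen from the C17 methyl or from C9, giving the 8(17)- or 8(9)-ene. The fallback sets out from 2 and comes back at 3, and fixes the position of the double bond by construction. Dehydration with SOCl2/pyridine at −78 °C, which for an equatorial tertiary oxygen takes a methyl hydrogen, should give the exocyclic alkene (13R)-13-(triethylsilyloxy)labda-8(17),14-diene F1. Epoxidation with mCPBA gives the 8α,17-epoxide F2, and periodic acid cleaves it to the 17-nor-8-ketone F3. Kinetic deprotonation with LiN(iPr)2 occurs at the C7 methylene and not at the hindered C9 methine, and PhNTf2 gives the 7-en-8-yl triflate F4. Coupling with Me2CuLi restores the C17 methyl and gives 3.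

Step 7: diversion of the cation. The tertiary C8 cation may lose a proton to give dienes, or the mesylate may ionise before water is present and be captured by other nucleophiles. The fallback sets out from 6 and comes back at 12, and enlarges the ring through a radical instead of a cation. Baeyer–Villiger oxidation of the enal (H2O2, catalytic 2-nitrobenzeneseleninic acid) gives the enol formate F5. MeLi (2 equiv) then Me3SiCl gives the regiodefined trimethylsilyl enol ether F6. Simmons–Smith cyclopropanation on the α face gives the siloxycyclopropane F7. Aerobic ring-opening oxygenation (catalytic VO(acac)2, O2, EtOH, then Me2S) cleaves the C6–C8 bond to the ring-enlarged β-keto radical, which is trapped by O2 at C8, and gives the β-hydroxy ketone 12.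

Step 9: wrong facial outcome or over-reduction. Protonation may occur from the open α face to give the axial 6β-alcohol, the allylic silyloxy group may be lost reductively, or retro-aldol cleavage of the β-hydroxy ketone may intervene. The fallback sets out from 10 and comes back at 13, and avoids the ketone altogether. Epoxide 11 is isolated after the mCPBA stage and rearranged with MgBr2·OEt2 (Meinwald rearrangement); equilibration with DBU gives the equatorial 6α-carbaldehyde F8. Baeyer–Villiger oxidation (mCPBA, NaHCO3) with retention at C6 gives the 6α-formate F9, and K2CO3/MeOH gives 13.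

**Further compounds**

F1 | step 2 | (13R)-13-(triethylsilyloxy)labda-8(17),14-diene | C=C[C@](C)(O[Si](CC)(CC)CC)CC[C@@H]1[C@@]2(C)CCCC(C)(C)[C@@H]2CCC1=C
F2 | step 2 | (13R)-8α,17-epoxy-13-(triethylsilyloxy)labd-14-ene | C=C[C@](C)(O[Si](CC)(CC)CC)CC[C@@H]1[C@@]2(C)CCCC(C)(C)[C@@H]2CC[C@]13CO3
F3 | step 2 | (13R)-13-(triethylsilyloxy)-17-norlabd-14-en-8-one | C=C[C@](C)(O[Si](CC)(CC)CC)CC[C@@H]1[C@@]2(C)CCCC(C)(C)[C@@H]2CCC1=O
F4 | step 2 | (13R)-13-(triethylsilyloxy)-17-norlabda-7,14-dien-8-yl trifluoromethanesulfonate | C=C[C@](C)(O[Si](CC)(CC)CC)CC[C@@H]1[C@@]2(C)CCCC(C)(C)[C@@H]2CC=C1OS(=O)(=O)C(F)(F)F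
F5 | step 7 | B-nor enol formate (OCHO on C6, C6=C8, CH3 on C8) | C=C[C@](C)(O[Si](CC)(CC)CC)CC[C@H]1C(C)=C(OC=O)[C@H]2C(C)(C)CCC[C@]12C
F6 | step 7 | B-nor trimethylsilyl enol ether (OSiMe3 on C6, C6=C8) | C=C[C@](C)(O[Si](CC)(CC)CC)CC[C@H]1C(C)=C(O[Si](C)(C)C)[C@H]2C(C)(C)CCC[C@]12C
F7 | step 7 | siloxycyclopropane (α-face CH2 bridging C6 and C8, OSiMe3 on C6) | C=C[C@](C)(O[Si](CC)(CC)CC)CC[C@H]1[C@]3(C)C[C@]3(O[Si](C)(C)C)[C@H]2C(C)(C)CCC[C@]12C
F8 | step 9 | (13R)-6α-formyl-13-(triethylsilyloxy)labd-14-en-8α-ol | C=C[C@](C)(O[Si](CC)(CC)CC)CC[C@@H]1[C@@]2(C)CCCC(C)(C)[C@@H]2[C@@H](C=O)C[C@@]1(C)O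
F9 | step 9 | (13R)-6α-formyloxy-13-(triethylsilyloxy)labd-14-en-8α-ol | C=C[C@](C)(O[Si](CC)(CC)CC)CC[C@@H]1[C@@]2(C)CCCC(C)(C)[C@@H]2[C@@H](OC=O)C[C@@]1(C)O
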